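**Retrosynthetic overview**
1. Target 29 ⇐ trans-hydroazulenone 11 by late functional-group steps: C2 acetate (C4-OH-directed reduction of a C2 ketone, then acetylation), C4 carbinol (i-PrCeCl2 on a C4 ketone), C6 ester (Mitsunobu inversion), C8 methyl alkene (enol triflate, Negishi).
2. 11 ⇐ cis-hydroazulenone 10 (C5 epimerisation) ⇐ decalin diol monomesylate 8: disconnect C1–C5, reconnect C1–C6 (alkoxide-driven pinacol-type 1,2-shift).
3. 8 ⇐ (R)-Wieland–Miescher ketone 1: bis-ketalisation with alkene shift to C5=C6, C4 allylic oxidation, reduction and PMB protection, osmylation anti to the methyl, C5 mesylation.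
4. Feature used: quaternary C1 (angular methyl) flanked by oxygenated C2 and 1,4 across the ring from carbonyl-level C8. This is the Wieland–Miescher pattern once the C1–C5 bond of the cyclopentane (C1–C2–C3–C4–C5) is returned to C6, which turns the seven-membered ring (C1, C5–C10) back into a cyclohexane.
5. Ring order: both six-membered rings come with 1; the five- and seven-membered rings form together in step 7.

Key step: step 7

Conventions and assumption: C1 is the quaternary carbon with the angular methyl, C2–C5 are the carbons that end in the five-membered ring (C2 next to C1), and C6–C10 complete the seven-membered ring (C6 next to C5, C10 next to C1). α is the face carrying the C1 methyl, β the opposite face. The 4α configuration set in step 3 assumes axial hydride delivery; this centre is removed again at ketone 24.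

**Step 1**
Reactants: 1 (R)-Wieland–Miescher ketone; 2 ethylene glycol
Product: 3 C2,C8-bis(ethylene ketal) with the alkene at C5=C6
Conditions: 2 (5 equiv), p-TsOH·H2O (cat.), benzene, reflux, Dean–Stark
Reagents that add atoms: none
Why: Acid-catalysed ketalisation of both carbonyls; the enone ketal forms through the dienol ether, so the alkene moves out of conjugation to C5=C6 (as Δ4-3-ketones give Δ5-3-ketals), and C1 is untouched.

**Step 2**
Reactants: 3 bis-ketal
Product: 4 bis-ketal 4-en-one (C4=O conjugated with C5=C6)
Conditions: Rh2(cap)4 (1 mol%), t-BuOOH (70% aq., 5 equiv), K2CO3, CH2Cl2, rt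
Reagents that add atoms: tert-butyl hydroperoxide CC(C)(C)OO
Why: Rhodium-catalysed allylic C–H oxidation (tert-butylperoxyl radical) at C4, the unhindered allylic methylene; C7 is flanked by the C8 ketal carbon and deactivated, as Δ5-3-ketal steroids are oxidised at C7.

**Step 3**
Reactants: 4 enone
Product: 5 4α-allylic alcohol (OH cis to the C1 methyl)
Conditions: NaBH4, CeCl3·7H2O, MeOH, −40 → 0 °C
Reagents that add atoms: none
Why: Luche 1,2-reduction; hydride is expected to enter C4 axially on the β face (as in Δ5-7-keto steroids), giving the pseudo-equatorial 4α-alcohol.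

**Step 4**
Reactants: 5 allylic alcohol
Product: 6 4α-(4-methoxybenzyl) ether
Conditions: NaH, PMBCl, n-Bu4NI (cat.), THF–DMF, 0 °C → rt
Reagents that add atoms: 4-methoxybenzyl chloride COc1ccc(CCl)cc1
Why: Williamson etherification; the ether keeps the C4 oxygen from being mesylated or from triggering a competing shift in step 7, and PMB can later be removed without touching silyl ethers.

**Step 5**
Reactants: 6 PMB ether
Product: 7 5β,6β-diol (trans-decalin; C6-OH axial, C5-OH equatorial)
Conditions: K2OsO2(OH)4 (5 mol%), NMO, MeSO2NH2, acetone–H2O (4:1), rt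
Reagents that add atoms: N-methylmorpholine N-oxide C[N+]1([O-])CCOCC1; water O
Why: Upjohn syn-dihydroxylation; osmium adds to the face of C5=C6 opposite the axial C1 methyl and anti to the allylic C4 ether (Kishi model), setting C5 and C6 as the 5β,6β-diol.

**Step 6**
Reactants: 7 diol
Product: 8 5β-mesylate with free 6β-hydroxyl (key-step precursor)
Conditions: MsCl, Et3N, DMAP (cat.), CH2Cl2, −10 °C
Reagents that add atoms: methanesulfonyl chloride CS(=O)(=O)Cl
Why: Sulfonylation of the only secondary hydroxyl with retention at C5; the tertiary C6 hydroxyl does not react.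

**Step 7**
Reactants: 8 diol monomesylate
Product: 10 cis-fused hydroazulen-6-one bis-ketal (H5 α; 4α-OPMB), via potassium C6-alkoxide 9 (not isolated)
Conditions: KOt-Bu (1.05 equiv), t-BuOH–THF (1:4), 0 °C, then pH 7 buffer
Reagents that add atoms: none
Why: tert-Butoxide deprotonates the tertiary C6 hydroxyl, and the alkoxide pushes the C1–C6 ring-fusion bond, which is antiperiplanar to the equatorial C5–OMs bond in the rigid trans-decalin, onto C5 as mesylate leaves (pinacol-type 1,2-alkyl shift, the classical route from decalin-1,2-diol monosulfonates to hydroazulenones). This one migration closes the cyclopentane C1–C2–C3–C4–C5 by C1–C5 bond formation through a three-centre suprafacial shift (contraction of the ring that held C1–C6) and enlarges the other ring to the cycloheptanone C1–C5–C6–C7–C8–C9–C10 by inserting C5 between C1 and C6, with C6 becoming the carbonyl. C1 migrates with retention, so the quaternary centre of 1 is carried over; C5 is attacked anti to the leaving group and inverted, which leaves H5 on the α face and gives the cis ring fusion stereospecifically. The step needs C1 to migrate rather than C7 or C3 and needs no epoxide closure: C7 is gauche to the leaving group, the C3–C4 bond is also antiperiplanar but C4 carries an ether and not an alkoxide, and the cis diol (axial O−, equatorial OMs) cannot reach the anti geometry an epoxide would require. Only a slight excess of base at 0 °C is used so that the β-oxygenated ketone is exposed to base as briefly as possible.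

**Step 8**
Reactants: 10 cis-fused ketone
Product: 11 trans-fused hydroazulen-6-one bis-ketal (H5 β)
Conditions: DBU (0.3 equiv), toluene, rt → 40 °C
Reagents that add atoms: none
Why: Epimerisation α to the ketone by reversible enolisation at C5 should shift the ring fusion toward the trans isomer (H5 anti to the angular methyl), which is expected to be the more stable one in angular-methyl hydroazulen-ones of this type; unchanged 10 is recycled.

**Step 9**
Reactants: 11 trans-fused ketone
Product: 12 6α-alcohol (OH cis to the C1 methyl)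
Conditions: NaBH4, MeOH–THF, −20 → 0 °C
Reagents that add atoms: none
Why: Hydride reduction from the β face of the C6 carbonyl, away from the 1,3-related angular methyl and the C4 ether, gives the pseudo-axial 6α-alcohol, as 6-keto steroids give the alcohol syn to the angular methyl.

**Step 10**
Reactants: 12 6α-alcohol
Product: 13 6α-tert-butyldimethylsilyl ether
Conditions: TBSOTf, 2,6-lutidine, CH2Cl2, −78 → 0 °C
Reagents that add atoms: tert-butyldimethylsilyl triflate CC(C)(C)[Si](C)(C)OS(=O)(=O)C(F)(F)F
Why: Silylation of the hindered secondary alcohol with the silyl triflate; the ether carries C6–O through the C8 enolate chemistry as a group that is neither an acyl group nor a good leaving group.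

**Step 11**
Reactants: 13 silyl ether
Product: 14 C8 ketone (C2 ketal retained)
Conditions: PPTS (0.2 equiv), acetone–H2O (10:1), rt
Reagents that add atoms: water O
Why: Acid-catalysed ketal hydrolysis, selective for the unhindered cycloheptanone ketal; the C2 dioxolane next to quaternary C1 reacts much more slowly (as 17- versus 3-ketals in steroids).

**Step 12**
Reactants: 14 C8 ketone
Product: 16 C8=C9 enol triflate, via potassium C8 enolate 15 (not isolated)
Conditions: KHMDS, THF, −78 °C; then Comins' reagent, −78 °C
Reagents that add atoms: N-(5-chloro-2-pyridyl)bis(trifluoromethanesulfonimide) FC(F)(F)S(=O)(=O)N(c1ccc(Cl)cn1)S(=O)(=O)C(F)(F)F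
Why: Kinetic deprotonation by the bulky amide at the less hindered C9 methylene, remote from the silyloxy-bearing C6 (β-silyloxy ketones enolise away from the oxygenated carbon), followed by O-triflation of the enolate, fixes the C8=C9 regiochemistry.

**Step 13**
Reactants: 16 enol triflate
Product: 17 8-methyl C8=C9 alkene (6α-OTBS, 4α-OPMB, C2 ketal)
Conditions: MeZnCl (2 equiv), Pd(PPh3)4 (5 mol%), THF, rt → 45 °C
Reagents that add atoms: methylzinc chloride C[Zn]Cl
Why: Negishi cross-coupling of the alkenyl triflate places the methyl on C8 with the alkene position unchanged.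

**Step 14**
Reactants: 17 silyl ether
Product: 18 6α-alcohol with 8-methyl C8=C9 alkene
Conditions: TBAF, THF, rt → 45 °C
Reagents that add atoms: none
Why: Fluoride-mediated desilylation of the only silyl ether frees the 6α-hydroxyl; ketal, PMB ether and alkene are inert.

**Step 15**
Reactants: 19 4-hydroxybenzoic acid
Product: 21 4-(tert-butyldimethylsilyloxy)benzoic acid, via bis-silylated silyl ester 20 (not isolated)
Conditions: TBSCl (2.3 equiv), imidazole, DMF, rt; then AcOH–THF–H2O, rt
Reagents that add atoms: tert-butyldimethylsilyl chloride CC(C)(C)[Si](C)(C)Cl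
Why: Silylation of both acidic hydroxyls followed by selective solvolysis of the labile silyl ester leaves only the phenol protected.

**Step 16**
Reactants: 18 6α-alcohol; 21 4-(tert-butyldimethylsilyloxy)benzoic acid
Product: 22 6β-[4-(tert-butyldimethylsilyloxy)benzoate]
Conditions: PPh3, DIAD, toluene, 0 °C → rt
Reagents that add atoms: none
Why: Mitsunobu esterification; the C6 oxyphosphonium is displaced by the carboxylate with inversion, so the ester ends on the β face (cis to H5, trans to the angular methyl).

**Step 17**
Reactants: 22 PMB ether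
Product: 23 4α-alcohol
Conditions: DDQ, CH2Cl2–pH 7 phosphate buffer, 0 °C → rt
Reagents that add atoms: none
Why: Oxidative PMB cleavage (hydride abstraction to the oxocarbenium ion, then hydrolysis); aryl silyl ether, ester, ketal and trisubstituted alkene are stable.

**Step 18**
Reactants: 23 4α-alcohol
Product: 24 C4 ketone
Conditions: Dess–Martin periodinane, NaHCO3, CH2Cl2, 0 °C → rt
Reagents that add atoms: none
Why: Dess–Martin oxidation under buffered, non-basic conditions should give the β-acyloxy ketone without epimerisation at C5 or elimination of the C6 ester.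

**Step 19**
Reactants: 24 C4 ketone
Product: 25 4α-hydroxy-4β-isopropyl tertiary alcohol
Conditions: i-PrMgCl, anhydrous CeCl3, THF, −78 °C (1 h), then 24, −78 → −40 °C; aq. NH4Cl
Reagents that add atoms: isopropylmagnesium chloride CC(C)[Mg]Cl
Why: Organocerium (Imamoto) 1,2-addition; the weakly basic reagent should add to the enolisable cyclopentanone without enolisation, ester attack or loss of the C6 ester, and it approaches C4 from the β face, anti to the α-oriented C5–C6 bond and the C1 methyl, placing isopropyl β and hydroxyl α.

**Step 20**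
Reactants: 25 tertiary alcohol
Product: 26 C2 ketone (β-hydroxy ketone)
Conditions: PPTS, acetone–H2O (10:1), 50 °C
Reagents that add atoms: water O
Why: Acid-catalysed hydrolysis of the remaining ketal under weakly acidic conditions that should leave the tertiary β-hydroxyl, both esters and the aryl silyl ether untouched.

**Step 21**
Reactants: 26 β-hydroxy ketone
Product: 27 2β,4α-diol
Conditions: Me4NBH(OAc)3, MeCN–AcOH (1:1), −25 °C
Reagents that add atoms: none
Why: Evans–Saksena hydroxyl-directed reduction; the C4 hydroxyl binds boron and delivers hydride to the α face of the C2 carbonyl, giving the anti-1,3-diol with the new C2 hydroxyl β (trans to the angular methyl), and the reagent does not reduce esters.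

**Step 22**
Reactants: 27 diol
Product: 28 2β-acetate (phenol still silylated)
Conditions: Ac2O, pyridine, DMAP (cat.), CH2Cl2, 0 °C → rt
Reagents that add atoms: acetic anhydride CC(=O)OC(C)=O
Why: DMAP-catalysed acylation of the only secondary hydroxyl; the tertiary C4 hydroxyl is too hindered to react under these conditions.

**Step 23**
Reactants: 28 silyl-protected acetate
Product: 29 CNP0275279.1
Conditions: TBAF, AcOH (1:1), THF, 0 °C
Reagents that add atoms: none
Why: Fluoride cleavage of the aryl silyl ether, buffered with acetic acid so that the acetate and the benzoate are not touched.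

**Compound list**
1 | (R)-Wieland–Miescher ketone | O=C1CCCC2=CC(=O)CC[C@@]12C | starting material
2 | ethylene glycol | OCCO | starting material
3 | C2,C8-bis(ethylene ketal), alkene at C5=C6 | O1CCOC12CCC=C3CC4(OCCO4)CC[C@@]23C | intermediate
4 | bis-ketal 4-en-one (C4=O, C5=C6) | O1CCOC12CC(=O)C=C3CC4(OCCO4)CC[C@@]23C | intermediate
5 | 4α-allylic alcohol (OH cis to C1 methyl) | O1CCOC12C[C@H](O)C=C3CC4(OCCO4)CC[C@@]23C | intermediate
6 | 4α-PMB ether | O1CCOC12C[C@H](OCc5ccc(OC)cc5)C=C3CC4(OCCO4)CC[C@@]23C | intermediate
7 | 4α-OPMB 5β,6β-diol (trans-decalin) | O1CCOC12C[C@H](OCc5ccc(OC)cc5)[C@@H](O)[C@]3(O)CC4(OCCO4)CC[C@@]23C | intermediate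
8 | 5β-mesylate, 6β-OH, 4α-OPMB bis-ketal | O1CCOC12C[C@H](OCc5ccc(OC)cc5)[C@@H](OS(C)(=O)=O)[C@]3(O)CC4(OCCO4)CC[C@@]23C | intermediate
9 | potassium 6β-alkoxide of 8 | [K+].O1CCOC12C[C@H](OCc5ccc(OC)cc5)[C@@H](OS(C)(=O)=O)[C@]3([O-])CC4(OCCO4)CC[C@@]23C | intermediate
10 | cis-fused hydroazulen-6-one bis-ketal (H5 α, 4α-OPMB) | O1CCOC12C[C@H](OCc5ccc(OC)cc5)[C@H]3C(=O)CC4(OCCO4)CC[C@@]23C | intermediate
11 | trans-fused hydroazulen-6-one bis-ketal (H5 β) | O1CCOC12C[C@H](OCc5ccc(OC)cc5)[C@@H]3C(=O)CC4(OCCO4)CC[C@@]23C | intermediate
12 | 6α-alcohol | O1CCOC12C[C@H](OCc5ccc(OC)cc5)[C@@H]3[C@H](O)CC4(OCCO4)CC[C@@]23C | intermediate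
13 | 6α-OTBS ether | O1CCOC12C[C@H](OCc5ccc(OC)cc5)[C@@H]3[C@H](O[Si](C)(C)C(C)(C)C)CC4(OCCO4)CC[C@@]23C | intermediate
14 | C8 ketone (C2 ketal, 6α-OTBS, 4α-OPMB) | O1CCOC12C[C@H](OCc5ccc(OC)cc5)[C@@H]3[C@H](O[Si](C)(C)C(C)(C)C)CC(=O)CC[C@@]23C | intermediate
15 | potassium C8(O)=C9 enolate of 14 | [K+].O1CCOC12C[C@H](OCc5ccc(OC)cc5)[C@@H]3[C@H](O[Si](C)(C)C(C)(C)C)CC([O-])=CC[C@@]23C | intermediate
16 | C8=C9 enol triflate | O1CCOC12C[C@H](OCc5ccc(OC)cc5)[C@@H]3[C@H](O[Si](C)(C)C(C)(C)C)CC(OS(=O)(=O)C(F)(F)F)=CC[C@@]23C | intermediate
17 | 8-methyl C8=C9 alkene, 6α-OTBS | O1CCOC12C[C@H](OCc5ccc(OC)cc5)[C@@H]3[C@H](O[Si](C)(C)C(C)(C)C)CC(C)=CC[C@@]23C | intermediate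
18 | 8-methyl C8=C9 alkene, 6α-OH | O1CCOC12C[C@H](OCc5ccc(OC)cc5)[C@@H]3[C@H](O)CC(C)=CC[C@@]23C | intermediate
19 | 4-hydroxybenzoic acid | OC(=O)c1ccc(O)cc1 | starting material
20 | tert-butyldimethylsilyl 4-(tert-butyldimethylsilyloxy)benzoate | CC(C)(C)[Si](C)(C)OC(=O)c1ccc(O[Si](C)(C)C(C)(C)C)cc1 | intermediate
21 | 4-(tert-butyldimethylsilyloxy)benzoic acid | OC(=O)c1ccc(O[Si](C)(C)C(C)(C)C)cc1 | intermediate
22 | 6β-[4-(TBSO)benzoate], 4α-OPMB, C2 ketal | O1CCOC12C[C@H](OCc5ccc(OC)cc5)[C@@H]3[C@@H](OC(=O)c6ccc(O[Si](C)(C)C(C)(C)C)cc6)CC(C)=CC[C@@]23C | intermediate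
23 | 4α-alcohol, 6β-ester | O1CCOC12C[C@H](O)[C@@H]3[C@@H](OC(=O)c6ccc(O[Si](C)(C)C(C)(C)C)cc6)CC(C)=CC[C@@]23C | intermediate
24 | C4 ketone, 6β-ester | O1CCOC12CC(=O)[C@@H]3[C@@H](OC(=O)c6ccc(O[Si](C)(C)C(C)(C)C)cc6)CC(C)=CC[C@@]23C | intermediate
25 | 4α-hydroxy-4β-isopropyl compound, C2 ketal | O1CCOC12C[C@@](O)(C(C)C)[C@@H]3[C@@H](OC(=O)c6ccc(O[Si](C)(C)C(C)(C)C)cc6)CC(C)=CC[C@@]23C | intermediate
26 | C2 ketone with 4α-OH | O=C1C[C@@](O)(C(C)C)[C@@H]2[C@@H](OC(=O)c3ccc(O[Si](C)(C)C(C)(C)C)cc3)CC(C)=CC[C@@]12C | intermediate
27 | 2β,4α-diol | O[C@H]1C[C@@](O)(C(C)C)[C@@H]2[C@@H](OC(=O)c3ccc(O[Si](C)(C)C(C)(C)C)cc3)CC(C)=CC[C@@]12C | intermediate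
28 | 2β-acetate, aryl TBS ether | CC(=O)O[C@H]1C[C@@](O)(C(C)C)[C@@H]2[C@@H](OC(=O)c3ccc(O[Si](C)(C)C(C)(C)C)cc3)CC(C)=CC[C@@]12C | intermediate
29 | CNP0275279.1 | CC(=O)O[C@H]1C[C@@](O)(C(C)C)[C@@H]2[C@@H](OC(=O)c3ccc(O)cc3)CC(C)=CC[C@@]12C | target

**Step count**
Total: 23 steps. Longest linear sequence: 22 steps (1 → 29 through steps 1–14 and 16–23); step 15 is a one-step branch.

**Steps most likely to fail**

Step 7. Ionisation at C5 may be slowed by the electron-withdrawing C4 ether. The product ketone then stays in contact with alkoxide base and may enolise toward C7 with opening of the C8 dioxolane, or toward C5 with loss of the C4 ether. The fallback leaves the anionic manifold and uses a Lewis-acid-mediated rearrangement of the β-mesyloxy alcohol. It sets out from 8, which is treated with Et3Al in CH2Cl2 at −78 → 0 °C to give the diethylaluminium alkoxide F1. Aluminium also activates the mesylate, and the same antiperiplanar C1 shift should give ketone 10 with no enolate present. The fallback returns to the route at 10.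

Step 8. The equilibrium may not lie far enough on the trans side, because the C4 ether ends up cis to the C5–C6 bond in 11. Repeated enolisation may also cause the same β-eliminations as in step 7. The fallback replaces thermodynamic by kinetic control. It sets out from 10, which is converted under equilibrating silylation (TMSCl, Et3N, DMF, 80 °C) into the more substituted C5=C6 trimethylsilyl enol ether F2. The enol ether is cleaved with TBAF in the presence of acetic acid in THF at −78 °C. C5 should be protonated on the β face, since the α face is blocked by the C1 methyl and the C4 ether. The fallback returns to the route at 11.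

Step 16. Displacement at the hindered, pseudo-axial C6 oxyphosphonium may be slow, and anti elimination toward C5 or C7 may take over. The fallback avoids substitution at C6 altogether and sets out from 18. Dess–Martin oxidation (NaHCO3, CH2Cl2) gives the C6 ketone F3. Electron-transfer reduction with SmI2, H2O and Et3N in THF should then give the more stable pseudo-equatorial 6β-alcohol F4, in which the hydroxyl avoids the syn-1,3 interaction with the angular methyl. Esterification of F4 with acid 21 (EDC·HCl, DMAP, CH2Cl2) proceeds with retention and returns to the route at 22.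

**Further compounds**
F1 | step 7 | diethylaluminium 6β-alkoxide of mesylate 8 | O1CCOC12C[C@H](OCc5ccc(OC)cc5)[C@@H](OS(C)(=O)=O)[C@]3(O[Al](CC)CC)CC4(OCCO4)CC[C@@]23C
F2 | step 8 | C5=C6 trimethylsilyl enol ether of ketone 10 | O1CCOC12C[C@H](OCc5ccc(OC)cc5)C3=C(O[Si](C)(C)C)CC4(OCCO4)CC[C@@]23C
F3 | step 16 | C6 ketone from 18 (trans-fused, 8-methyl C8=C9 alkene) | O1CCOC12C[C@H](OCc5ccc(OC)cc5)[C@@H]3C(=O)CC(C)=CC[C@@]23C
F4 | step 16 | 6β-alcohol (C6 epimer of 18) | O1CCOC12C[C@H](OCc5ccc(OC)cc5)[C@@H]3[C@@H](O)CC(C)=CC[C@@]23C
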